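(The data are simulated for substances that don't exist; noise was put on by code.)

Monday's first reading gave my estimate of the number I wanted, the start ratio S: D over G as they first come from L + E, the selectivity factor of the two branches. I reckoned the late share first, because there two runs could be held against each other.

| setting | Saturday's | Wednesday's | Monday's | flask |
|---|---|---|---|---|
| L | 19 mM | 19 mM | 38 mM | 19 mM |
| E | 95 mM | 95 mM | 95 mM | 95.0 mM |
| X | 13 µM | 21 µM | 9.5 µM | 9.5 µM |
| remark | run made earlier | run made earlier | run made earlier |  |
| time |  |  |  | 15 min |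

- Saturday's (time / min: D / %, G / %): 5.00: 31.8, 21.6; 10.0: 26.7, 15.9; 15.0: 25.0, 12.5; 20.0: 24.5, 11.2
- Wednesday's (time / min: D / %, G / %): 2.50: 39.9, 24.4; 6.00: 31.3, 19.7; 12.0: 25.2, 13.4; 20.0: 24.7, 11.0
- Monday's (time / min: D / %, G / %): 2.50: 39.1, 21.0; 6.00: 32.0, 18.8; 12.0: 27.4, 14.2; 20.0: 25.5, 10.7

(scatter of a reading: 0.5 percentage points)

- share of D in D plus G at 0.60 s
- share of D in D plus G at 20 s
- share of D in D plus G at 15 min

- the analysis behind the earlier runs scatters by 0.5 percentage points, standard deviation
- a reading or a percentage of D counts all its forms, free or not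

Saturday's run gives the share at 15.0 min directly:

share = 25.0 / (25.0 + 12.5) = 66.7 %

Wednesday's run, with more X, has to be read between 12.0 min and 20.0 min:

65.3 % to 69.2 %, which gives 66.8 % at 15 min

The two agree, at 13 µM and 21 µM of X, so I carried Saturday's figure over to the flask as my estimate.

For the start, two first readings at 2.50 min parted: Wednesday's gives 62.1 %, Monday's 65.1 %. Saturday's first reading gives 59.6 %, and the share sank as [X] times time grew, to 2.21 times Monday's on Wednesday and 2.74 times on Saturday. Monday's product was smaller than the other two, though its doubled [L] stayed unseparated, so I took Monday's reading as my estimate of the start: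

S = 39.1 / 21.0 = 1.86, start share S/(1 + S) = 65.0 %

The flask has Monday's [X], and 20 s is shorter than Monday's 2.50 min, so I used that share at both early times.

The forecast said 71 %, 69 % and 67 %: “Back-extrapolating gives D about 50 and G about 20–25 at zero time, so an early share near 70%.”

The flask gave 65.3 %, 65.5 % and 65.9 %.

    L + E ⇌ D (K = 60.5 M⁻¹, k = 13.7 M⁻¹ min⁻¹)
    L + E ⇌ G (K = 28.0 M⁻¹, k = 7.27 M⁻¹ min⁻¹)
    D + X ⇌ G + X, rate k3*[X]*[D] forward; the back reaction follows from the equilibrium constant (k = 1590 M⁻¹ min⁻¹)
    L + D ⇌ Q, settled at all times (K = 100 M⁻¹)
    X + D ⇌ J, settled at all times (K = 48.0 M⁻¹)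
    D ⇌ Z (K = 2.70, k = 0.315 min⁻¹)

My start share stood 0.29 percentage points below the flask's at 0.60 s, and my late share stood 0.80 points high. In this flask free D had a half-life of 3.1 min for going back through its making, short against 15 min, and the share had stood at 60.2 % at 7.50 min before it rose again to 65.9 % at 15 min. In a second flask with 24 mM of E, the other charges as in the first, both branches take L + E, so S gives the same 65.0 % at the start; computed, that flask gave 65.3 % at 0.60 s and 71.3 % at 15 min.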